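The ring is numbered O1–C2–C3–C4–C5–C6. Its neighbours C3 (ketone) and C4 (enol carbon) are both at carbonyl level, and C5 is sp2 and carries no configuration. The ring is therefore cut at C3–C4, a bond between two carbons that are both natural acceptors, and closed by reductive coupling. Samarium diiodide joins the two formyl groups of an acyclic dialdehyde and gives the tetrahydropyran-3,4-diol in one operation. The precursor is an O1-linked 1,6-dialdehyde that already holds both side chains and the (S)-centre C2. It is used as a C5 epimer mixture, because C3, C4 and C5 all end up sp2 after oxidation and enolisation.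

Key step: step 14

Assumption: the target is taken as the drawn C4-enol tautomer. C7 is the first CH2 of the hexenyl arm. Compounds with undefined C3, C4 or C5 are used as stereoisomer mixtures. Conjugate bases (alkoxides, enolates) made in situ from numbered compounds get no number of their own.

Structure check: the target has (2S) at the ring centre and (4R,5S) in the hexenyl arm, and both alkenes are E. Compounds 19 and 21 carry the same descriptors, so no structural correction is needed.

Design remarks:
- **Sensitivity of 19.** Dialdehyde 19 is base-sensitive at three places: the C2–H next to CHO, the β-alkoxy aldehyde unit C4–C5–C6–O1, and the possible C5-to-C3 aldol. Both formyl groups are therefore unveiled together, last, by a base-free oxidation, and 19 is used at once.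
- **O1–C6 bond.** It is made at oxygen, with retention at C2, using an allylic chloride before any ester is present.
- **Enoate geometry.** The E-enoate comes from a syn carbometalation, not from an olefination of a ketone.
- **C7–C8 bond.** It is made by an sp3–sp2 cross-coupling that leaves C5 unselective, which costs nothing.

Step 1
Reactants: 1 (R)-glycidol
Product: 2 (S)-4-methoxybenzyl glycidyl ether, (2S)-2-{[(4-methoxybenzyl)oxy]methyl}oxirane
Conditions: NaH, PMBCl, DMF, 0 °C → rt
Reagents that add atoms: 4-methoxybenzyl chloride, COc1ccc(CCl)cc1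
Why: Williamson etherification of the primary alkoxide leaves all four bonds at the epoxide CH untouched (the Payne shift of glycidol is degenerate and regenerates the same enantiomer), and the descriptor changes from R to S only because the CH2OPMB arm now outranks the ring CH2.

Step 2
Reactants: 2 (S)-4-methoxybenzyl glycidyl ether
Product: 3 (2S)-1-[(4-methoxybenzyl)oxy]pent-4-yn-2-ol
Conditions: HC≡CLi·H2NCH2CH2NH2, DMSO, 0 °C → rt; H2O
Reagents that add atoms: lithium acetylide–ethylenediamine complex, [Li+].[C-]#C.NCCN
Why: Epoxide alkynylation, in which the acetylide opens the oxirane by SN2 attack at the unsubstituted CH2, so the C–O bond at the future C2 is not involved and the (S)-carbinol keeps the chirality of the pool material.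

Step 3
Reactants: 3 (2S)-1-[(4-methoxybenzyl)oxy]pent-4-yn-2-ol
Product: 5 (2S,4E)-5-iodo-1-[(4-methoxybenzyl)oxy]-4-methylpent-4-en-2-ol, via alkenylalane 4 (not isolated)
Conditions: Me3Al (3 equiv), Cp2ZrCl2 (0.25 equiv), CH2Cl2, 0 °C → rt; then I2, THF, −30 °C; aq. Rochelle salt
Reagents that add atoms: trimethylaluminium, C[Al](C)C; iodine, II
Why: Negishi zirconium-catalysed carboalumination adds methyl and aluminium syn across the terminal alkyne with aluminium at the terminus (the hydroxyl is parked as its aluminium alkoxide), and iodinolysis of the C–Al bond with retention should give the E-trisubstituted alkenyl iodide as one geometric isomer.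

Step 4
Reactants: 6 3-chloro-2-(chloromethyl)prop-1-ene
Product: 7 2-(chloromethyl)prop-2-en-1-yl 4-methoxybenzyl ether
Conditions: PMBOH, NaH, THF, 0 °C; then 6 (3 equiv), 0 → 50 °C
Reagents that add atoms: 4-methoxybenzyl alcohol, COc1ccc(CO)cc1
Why: Williamson mono-etherification of a symmetrical bis-allylic dichloride, held at one substitution by the excess of 6, supplies the four-carbon unit C4–C5(=C7H2)–C6.

Step 5
Reactants: 5 (2S,4E)-5-iodo-1-[(4-methoxybenzyl)oxy]-4-methylpent-4-en-2-ol; 7 2-(chloromethyl)prop-2-en-1-yl 4-methoxybenzyl ether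
Product: 8 (2S,4E)-5-iodo-4-methyl-1-(PMBO)pent-4-en-2-yl 2-[(PMBO)methyl]prop-2-en-1-yl ether
Conditions: NaH, DMF, 0 °C; then 7, 0 °C → rt
Reagents that add atoms: none
Why: Williamson etherification with a reactive allylic chloride forms the O1–C6 bond at oxygen, so C2 keeps its configuration, and at this stage the molecule holds no ester, no acidic C–H and no silyl group that could migrate to the alkoxide.

Step 6
Reactants: 8 alkenyl iodide ether; 9 tert-butyl 6-hydroxyhexanoate
Product: 10 6-tert-butoxy-6-oxohexyl (2E,5S)-3-methyl-6-(PMBO)-5-({2-[(PMBO)methyl]prop-2-en-1-yl}oxy)hex-2-enoate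
Conditions: CO (1 atm), Pd(PPh3)4 (5 mol %), 9 (3 equiv), Et3N, DMF, 60 °C
Reagents that add atoms: carbon monoxide, [C-]#[O+]
Why: Palladium-catalysed alkoxycarbonylation of an alkenyl iodide (oxidative addition, CO insertion, alcoholysis) proceeds with retention at the sp2 carbon, so the E-iodide becomes the E-enoate and the whole ester arm is attached in one convergent step.

Step 7
Reactants: 11 ethyl (S)-3-hydroxybutanoate
Product: 12 ethyl (2S,3S)-3-hydroxy-2-methylbutanoate
Conditions: LDA (2.2 equiv), THF, −78 → −20 °C; MeI, DMPU, −78 → 0 °C; H2O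
Reagents that add atoms: iodomethane, CI
Why: Fráter–Seebach alkylation, in which the chelated enolate formed by double deprotonation is methylated on the face opposite to the C3 methyl group, so the resident (S)-carbinol centre sets the new centre and the anti (2S,3S) isomer should strongly predominate.

Step 8
Reactants: 12 ethyl (2S,3S)-3-hydroxy-2-methylbutanoate
Product: 13 ethyl (2S,3S)-3-[(tert-butyldimethylsilyl)oxy]-2-methylbutanoate
Conditions: TBSCl, imidazole, DMF, rt
Reagents that add atoms: tert-butyldimethylsilyl chloride, CC(C)(C)[Si](C)(C)Cl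
Why: Standard imidazole-promoted silylation of a secondary alcohol, which touches no stereocentre.

Step 9
Reactants: 13 ethyl (2S,3S)-3-[(tert-butyldimethylsilyl)oxy]-2-methylbutanoate
Product: 14 (2S,3S)-3-[(tert-butyldimethylsilyl)oxy]-2-methylbutanal
Conditions: DIBAL-H (1.1 equiv), CH2Cl2, −78 °C; aq. Rochelle salt
Reagents that add atoms: none
Why: Partial reduction of an ester with one equivalent of DIBAL-H at −78 °C is the standard way to the aldehyde for β-silyloxy esters, and the base-free work-up spares the α-stereocentre.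

Step 10
Reactants: 14 (2S,3S)-3-[(tert-butyldimethylsilyl)oxy]-2-methylbutanal
Product: 15 (1E,3R,4S)-4-[(tert-butyldimethylsilyl)oxy]-1-iodo-3-methylpent-1-ene
Conditions: CrCl2 (6 equiv), CHI3 (2 equiv), THF–dioxane (1:6), 0 °C → rt
Reagents that add atoms: iodoform, IC(I)I
Why: Takai olefination, whose geminal dichromium reagent adds to the aldehyde and eliminates to the E-alkenyl iodide, favoured further by the α-branch, in a non-basic medium that cannot epimerise the α-centre (its descriptor becomes R only through the change of substituent ranking).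

Step 11
Reactants: 10 enoate with the 1,1-disubstituted alkene; 15 (E)-alkenyl iodide
Product: 17 6-tert-butoxy-6-oxohexyl (2E,5S)-5-{[(4E,6R,7S)-7-(TBSO)-6-methyl-2-[(PMBO)methyl]oct-4-en-1-yl]oxy}-3-methyl-6-(PMBO)hex-2-enoate (C5 epimers), via B-alkyl-9-BBN 16 (not isolated)
Conditions: 9-BBN, THF, rt; then 15, PdCl2(dppf) (5 mol %), AsPh3, Cs2CO3, DMF–H2O, rt
Reagents that add atoms: none
Why: B-alkyl Suzuki–Miyaura coupling, in which 9-BBN adds only to the 1,1-disubstituted alkene (boron on C7H2, the electron-poor trisubstituted enoate being inert) and the sp3–sp2 coupling retains the E geometry of 15, while the unselective new centre C5 is of no consequence.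

Step 12
Reactants: 17 bis-PMB ether
Product: 18 6-tert-butoxy-6-oxohexyl (2E,5S)-5-{[(4E,6R,7S)-7-(TBSO)-2-(hydroxymethyl)-6-methyloct-4-en-1-yl]oxy}-6-hydroxy-3-methylhex-2-enoate (1,6-diol, C5 epimers)
Conditions: DDQ (2.6 equiv), CH2Cl2–pH 7 buffer (10:1), 0 °C
Reagents that add atoms: none
Why: Oxidative cleavage of 4-methoxybenzyl ethers with DDQ (benzylic hydride abstraction, then hydrolysis) frees both primary alcohols at once at neutral pH and is orthogonal to the silyl ether, both esters and both alkenes.

Step 13
Reactants: 18 1,6-diol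
Product: 19 6-tert-butoxy-6-oxohexyl (2E,5S)-5-{[(4E,6R,7S)-7-(TBSO)-2-formyl-6-methyloct-4-en-1-yl]oxy}-3-methyl-6-oxohex-2-enoate (O1-linked 1,6-dialdehyde, C5 epimers)
Conditions: Dess–Martin periodinane (2.5 equiv), CH2Cl2, 0 °C → rt; short silica plug, toluene azeotrope, used at once
Reagents that add atoms: none
Why: Dess–Martin oxidation converts both primary alcohols quickly and without any base, which avoids epimerisation at C2, loss of O1 by β-elimination across C5–C6 and the C5-to-C3 aldol.

Step 14
Reactants: 19 O1-linked 1,6-dialdehyde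
Product: 21 tert-butyl 6-{[(2E)-4-{(2S)-5-[(2E,4R,5S)-5-(TBSO)-4-methylhex-2-en-1-yl]-3,4-dihydroxyoxan-2-yl}-3-methylbut-2-enoyl]oxy}hexanoate (mixture at C3, C4, C5), via samarium diolate 20 (not isolated)
Conditions: SmI2 (0.1 M in THF, 3 equiv), t-BuOH (2 equiv), THF, −78 → −20 °C, slow addition of 19 (final ca. 5 mM), no HMPA, no MeOH; aq. Rochelle salt
Reagents that add atoms: none
Why: Each formyl group takes one electron from Sm(II) to give a samarium(III) ketyl, the ketyl carbon adds to the second, samarium-bound carbonyl carbon, and the second electron completes diolate 20, which is protonated to 21. This is the samarium diiodide intramolecular pinacol coupling of 1,6-dialdehydes, well established for six-membered 1,2-diols from sugar-derived α-alkoxy dialdehydes. The single ring formed, O1–C2–C3–C4–C5–C6, closes in the 6-exo-trig mode, since the attacked C=O lies outside the new ring. The new centres C3 and C4 are governed by the samarium bridge between the two oxygens (cis-diol preferred) and by the equatorial C2 arm, but no control is needed because C3, C4 and C5 are all flattened in step 15. The step needs chemoselectivity for the two aldehydes, which accept an electron far more readily than the hindered enoate, the isolated E-alkene or the esters; the only nearby radical trap, 4-exo addition of the C3 ketyl to the enoate β-carbon, would have to build a quaternary centre in a cyclobutane and depends on methanol as co-solvent, which is left out. The medium is cold and non-basic, so the C2–H, the C2–O1 bond and the β-alkoxy aldehyde unit should survive.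

Step 15
Reactants: 21 tetrahydropyran-3,4-diol
Product: 23 tert-butyl 6-{[(2E)-4-{(2S)-5-[(2E,4R,5S)-5-(TBSO)-4-methylhex-2-en-1-yl]-4-hydroxy-3-oxo-3,6-dihydro-2H-pyran-2-yl}-3-methylbut-2-enoyl]oxy}hexanoate (protected diosphenol), via 3,4-dione 22 (not isolated)
Conditions: IBX (3 equiv), DMSO, rt
Reagents that add atoms: none
Why: IBX oxidation of a vicinal diol is known to give the α-diketone without glycol C–C cleavage, and dione 22 should enolise away from the oxygen-bearing C2 (as kinetic enolisation of α-alkoxy ketones generally does) towards C5–H to the hydrogen-bonded tetrasubstituted diosphenol, which erases C3, C4 and C5 while the base-free medium leaves C2 alone.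

Step 16
Reactants: 23 protected diosphenol
Product: 24 6,7-diketothiomarinolic acid C6, 6-{[(2E)-4-{(2S)-4-hydroxy-5-[(2E,4R,5S)-5-hydroxy-4-methylhex-2-en-1-yl]-3-oxo-3,6-dihydro-2H-pyran-2-yl}-3-methylbut-2-enoyl]oxy}hexanoic acid
Conditions: TFA–H2O (9:1), CH2Cl2, 0 °C → rt
Reagents that add atoms: none
Why: Acidolysis removes the tert-butyl ester by alkyl–oxygen fission and hydrolyses the secondary silyl ether in the same pot, with water suppressing trifluoroacetate formation, while the primary enoate ester, both alkenes and the diosphenol are spectators and no base ever meets the C2–H.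

Compound list

1 | (R)-glycidol | OC[C@@H]1CO1 | starting material
2 | (S)-4-methoxybenzyl glycidyl ether | COc1ccc(COC[C@@H]2CO2)cc1 | intermediate
3 | (2S)-1-[(4-methoxybenzyl)oxy]pent-4-yn-2-ol | C#CC[C@@H](COCc1ccc(OC)cc1)O | intermediate
4 | (E)-alkenyl(dimethyl)alane, O-dimethylaluminium alkoxide of 3 after methylalumination | C/C(=C\[Al](C)C)C[C@@H](COCc1ccc(OC)cc1)O[Al](C)C | intermediate
5 | (2S,4E)-5-iodo-1-[(4-methoxybenzyl)oxy]-4-methylpent-4-en-2-ol | C/C(=C\I)C[C@@H](COCc1ccc(OC)cc1)O | intermediate
6 | 3-chloro-2-(chloromethyl)prop-1-ene | C=C(CCl)CCl | starting material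
7 | 2-(chloromethyl)prop-2-en-1-yl 4-methoxybenzyl ether | C=C(CCl)COCc1ccc(OC)cc1 | intermediate
8 | (2S,4E)-5-iodo-4-methyl-1-(PMBO)pent-4-en-2-yl 2-[(PMBO)methyl]prop-2-en-1-yl ether | C/C(=C\I)C[C@@H](COCc1ccc(OC)cc1)OCC(=C)COCc1ccc(OC)cc1 | intermediate
9 | tert-butyl 6-hydroxyhexanoate | CC(C)(C)OC(=O)CCCCCO | starting material
10 | 6-tert-butoxy-6-oxohexyl (2E,5S)-3-methyl-6-(PMBO)-5-({2-[(PMBO)methyl]prop-2-en-1-yl}oxy)hex-2-enoate | C/C(=C\C(=O)OCCCCCC(=O)OC(C)(C)C)C[C@@H](COCc1ccc(OC)cc1)OCC(=C)COCc1ccc(OC)cc1 | intermediate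
11 | ethyl (S)-3-hydroxybutanoate | CCOC(=O)C[C@H](C)O | starting material
12 | ethyl (2S,3S)-3-hydroxy-2-methylbutanoate | CCOC(=O)[C@@H](C)[C@H](C)O | intermediate
13 | ethyl (2S,3S)-3-[(tert-butyldimethylsilyl)oxy]-2-methylbutanoate | CCOC(=O)[C@@H](C)[C@H](C)O[Si](C)(C)C(C)(C)C | intermediate
14 | (2S,3S)-3-[(tert-butyldimethylsilyl)oxy]-2-methylbutanal | O=C[C@@H](C)[C@H](C)O[Si](C)(C)C(C)(C)C | intermediate
15 | (1E,3R,4S)-4-[(tert-butyldimethylsilyl)oxy]-1-iodo-3-methylpent-1-ene | I/C=C/[C@@H](C)[C@H](C)O[Si](C)(C)C(C)(C)C | intermediate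
16 | B-alkyl-9-BBN from hydroboration of 10 (boron on C7) | C/C(=C\C(=O)OCCCCCC(=O)OC(C)(C)C)C[C@@H](COCc1ccc(OC)cc1)OCC(COCc1ccc(OC)cc1)CB1C2CCCC1CCC2 | intermediate
17 | coupled bis-PMB ether (C5 epimers) | C/C(=C\C(=O)OCCCCCC(=O)OC(C)(C)C)C[C@@H](COCc1ccc(OC)cc1)OCC(COCc1ccc(OC)cc1)C/C=C/[C@@H](C)[C@H](C)O[Si](C)(C)C(C)(C)C | intermediate
18 | O1-linked 1,6-diol (C5 epimers) | C/C(=C\C(=O)OCCCCCC(=O)OC(C)(C)C)C[C@@H](CO)OCC(CO)C/C=C/[C@@H](C)[C@H](C)O[Si](C)(C)C(C)(C)C | intermediate
19 | (2S)-O1-linked 1,6-dialdehyde (C5 epimers), key-step precursor | C/C(=C\C(=O)OCCCCCC(=O)OC(C)(C)C)C[C@@H](C=O)OCC(C=O)C/C=C/[C@@H](C)[C@H](C)O[Si](C)(C)C(C)(C)C | intermediate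
20 | bis(diiodosamarium(III)) 3,4-diolate | C/C(=C\C(=O)OCCCCCC(=O)OC(C)(C)C)C[C@@H]1OCC(C/C=C/[C@@H](C)[C@H](C)O[Si](C)(C)C(C)(C)C)C(O[Sm](I)I)C1O[Sm](I)I | intermediate
21 | (2S)-tetrahydropyran-3,4-diol (mixture at C3, C4, C5), key-step product | C/C(=C\C(=O)OCCCCCC(=O)OC(C)(C)C)C[C@@H]1OCC(C/C=C/[C@@H](C)[C@H](C)O[Si](C)(C)C(C)(C)C)C(O)C1O | intermediate
22 | (2S)-tetrahydropyran-3,4-dione (C5 epimers) | C/C(=C\C(=O)OCCCCCC(=O)OC(C)(C)C)C[C@@H]1OCC(C/C=C/[C@@H](C)[C@H](C)O[Si](C)(C)C(C)(C)C)C(=O)C1=O | intermediate
23 | protected diosphenol (TBS ether, tert-butyl ester) | C/C(=C\C(=O)OCCCCCC(=O)OC(C)(C)C)C[C@@H]1OCC(C/C=C/[C@@H](C)[C@H](C)O[Si](C)(C)C(C)(C)C)=C(O)C1=O | intermediate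
24 | 6,7-diketothiomarinolic acid C6 | C/C(=C\C(=O)OCCCCCC(=O)O)C[C@@H]1OCC(C/C=C/[C@@H](C)[C@H](C)O)=C(O)C1=O | target

Total step count: 16.
Longest linear sequence: 11 steps from (R)-glycidol (steps 1, 2, 3, 5, 6, 11, 12, 13, 14, 15, 16).

Steps most likely to fail

1. Step 14.
- **What may go wrong:** the ketyl may be reduced further to the carbinol before it couples. The C3 ketyl may add to the enoate in a 4-exo mode. The C2–O1 bond next to the ketyl may be cleaved reductively. Samarium(III) may promote aldol or Tishchenko reactions of the dialdehyde.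
- **Fallback:** the C3–C4 bond is made without radicals, setting out from 19. An N-heterocyclic-carbene-catalysed intramolecular benzoin reaction is used (bicyclic triazolium salt 10 mol %, iPr2NEt 10 mol %, CH2Cl2, rt), a reaction known for sugar-derived α-alkoxy 1,6-dialdehydes. It turns the more electrophilic C3 formyl group into the acyl-anion equivalent, which attacks C4 and should give the 4-hydroxy-3-oxotetrahydropyran F1. One further oxidation (IBX, DMSO, rt) and enolisation bring the material back to the route at 23, so that 21 is bypassed.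

2. Step 15.
- **What may go wrong:** glycol C–C cleavage may occur. The electron-rich enol may be oxidised further during the long exposure needed for the second oxidation. Enolisation of the dione may run towards C2, which would scramble the only ring stereocentre and move the double bond next to O1.
- **Fallback:** the oxidation is staged with two different chemoselectivity principles, setting out from 21. One equivalent of IBX (DMSO, rt, short contact) should stop at the α-ketol, expected to be the 3-hydroxy-4-oxotetrahydropyran F2, because the C4 carbinol is the more electron-rich one. The ketol is isolated and then oxidised with copper(II) acetate in MeOH–AcOH at rt. This reagent attacks only α-ketols, works in weakly acidic medium, and should return the material to the route at 23.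

3. Step 16.
- **What may go wrong:** strong acid may catalyse migration of the enol or epimerisation at C2. The liberated carbinol may be trifluoroacetylated. The enol may capture the tert-butyl cation.
- **Fallback:** the order of events is changed so that only a mild desilylation follows the oxidation, setting out from 21. The tert-butyl ester is cleaved first with 85 % aqueous H3PO4 in toluene at rt, conditions that spare TBS ethers, to give the silyl-protected diol acid F3. IBX in DMSO then gives the silyl-protected diosphenol acid F4. HF·pyridine in THF (0 °C → rt) removes the silyl group and reaches the route again at 24.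

Further compounds

F1 | step 14 | tert-butyl 6-{[(2E)-4-{(2S)-5-[(2E,4R,5S)-5-(TBSO)-4-methylhex-2-en-1-yl]-4-hydroxy-3-oxooxan-2-yl}-3-methylbut-2-enoyl]oxy}hexanoate | C/C(=C\C(=O)OCCCCCC(=O)OC(C)(C)C)C[C@@H]1OCC(C/C=C/[C@@H](C)[C@H](C)O[Si](C)(C)C(C)(C)C)C(O)C1=O
F2 | step 15 | tert-butyl 6-{[(2E)-4-{(2S)-5-[(2E,4R,5S)-5-(TBSO)-4-methylhex-2-en-1-yl]-3-hydroxy-4-oxooxan-2-yl}-3-methylbut-2-enoyl]oxy}hexanoate | C/C(=C\C(=O)OCCCCCC(=O)OC(C)(C)C)C[C@@H]1OCC(C/C=C/[C@@H](C)[C@H](C)O[Si](C)(C)C(C)(C)C)C(=O)C1O
F3 | step 16 | 6-{[(2E)-4-{(2S)-5-[(2E,4R,5S)-5-(TBSO)-4-methylhex-2-en-1-yl]-3,4-dihydroxyoxan-2-yl}-3-methylbut-2-enoyl]oxy}hexanoic acid | C/C(=C\C(=O)OCCCCCC(=O)O)C[C@@H]1OCC(C/C=C/[C@@H](C)[C@H](C)O[Si](C)(C)C(C)(C)C)C(O)C1O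
F4 | step 16 | 6-{[(2E)-4-{(2S)-5-[(2E,4R,5S)-5-(TBSO)-4-methylhex-2-en-1-yl]-4-hydroxy-3-oxo-3,6-dihydro-2H-pyran-2-yl}-3-methylbut-2-enoyl]oxy}hexanoic acid | C/C(=C\C(=O)OCCCCCC(=O)O)C[C@@H]1OCC(C/C=C/[C@@H](C)[C@H](C)O[Si](C)(C)C(C)(C)C)=C(O)C1=O
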